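Numbering the core as 3,7-dioxabicyclo[3.3.0]octane (C1 carbinol, C2/C6 aryl carbons), the route rests on cutting the C1–C2 bond of ring A (C2–O3–C4–C5–C1): a tertiary carbinol C1 beside the benzylic, O3-bearing C2 is the retron of a [1,2]-Wittig shift. The precursor is a trans-fused 1,3-dioxane, the veratrylidene acetal joining O3 and the C1 oxygen of an α-hydroxy-γ-lactone that already holds ring B as its lactone. Enolisation at C1 and O-to-C migration of the acetal carbon contracts this six-membered acetal to ring A, forming the C1–C2 bond, the quaternary C1–OH centre and the C2 configuration in one operation. An auxiliary-controlled anti-aldol sets C5 and C6 beforehand.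

Key step: step 6

Remark: the MgCl2-catalysed anti-aldol is assumed to follow the chelated Z-enolate facial sense of imide alkylations, which is why the (R)-auxiliary is taken; ring B is C5–C6–O7–C8–C1.

Step 1
Reactants: 1 (R)-4-benzyl-1,3-oxazolidin-2-one; 2 methyl 4-chloro-4-oxobutanoate
Product: 3 succinate imide
Conditions: Et3N, DMAP (cat.), CH2Cl2, 0 °C to rt
Reagents that add atoms: none
Why: DMAP-catalysed N-acylation of the oxazolidinone by the acid chloride (nucleophilic acyl substitution) should proceed cleanly, leaves the methyl ester untouched and forms no stereocentre.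

Step 2
Reactants: 3 succinate imide; 4 3,4-dimethoxybenzaldehyde (veratraldehyde)
Product: 7 cis-lactone imide, via TMS aldol ether 5 (not isolated), via aldol hydroxy ester 6 (not isolated)
Conditions: MgCl2 (20 mol %), Et3N, Me3SiCl, EtOAc, 23 °C; then 1 M HCl, THF, 0 °C; then PPTS (cat.), PhMe, 50 °C
Reagents that add atoms: none
Why: In this MgCl2-catalysed anti-aldol of an N-acyloxazolidinone (Evans anti-aldol), soft enolisation should give only the chelated Z-enolate of the imide, which adds to the non-enolisable aldehyde on the face away from the benzyl group (setting C5) through the anti-selective transition state with silyl trapping (setting C6), after which desilylation and lactonisation by acyl substitution, which does not touch the C6–O bond, should give the lactone with aryl and acyl groups cis.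

Step 3
Reactants: 7 cis-lactone imide
Product: 8 hydroxymethyl lactone
Conditions: NaBH4, THF/H2O (4:1), 0 °C
Reagents that add atoms: none
Why: Reductive cleavage of the N-acyloxazolidinone should be chemoselective because the exocyclic imide carbonyl is much more electrophilic than the γ-lactone at 0 °C, so the auxiliary is released and C4 becomes the primary alcohol with C5 and C6 unchanged.

Step 4
Reactants: 8 hydroxymethyl lactone
Product: 10 diol lactone, via disodium alkoxide enolate 9 (not isolated)
Conditions: NaN(SiMe3)2 (2.2 equiv), THF, −78 °C; Davis oxaziridine, −78 °C; AcOH, −78 °C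
Reagents that add atoms: Davis oxaziridine (trans-3-phenyl-2-(phenylsulfonyl)oxaziridine), O=S(=O)(c1ccccc1)N1OC1c1ccccc1
Why: In this enolate hydroxylation with a Davis oxaziridine the oxidant should approach the lactone enolate anti to the cis-disposed C5 and C6 substituents, so the new C1 hydroxyl comes out trans to the hydroxymethyl group, while the enolate form protects the lactone carbonyl from the neighbouring alkoxide.

Step 5
Reactants: 10 diol lactone; 4 3,4-dimethoxybenzaldehyde (veratraldehyde)
Product: 11 acetal lactone
Conditions: PPTS (cat.), benzene, reflux, Dean–Stark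
Reagents that add atoms: none
Why: Acid-catalysed acetalisation of the 1,3-diol under thermodynamic control with azeotropic removal of water should give the trans-fused 1,3-dioxane, which has only one chair, with the aryl group equatorial at the new acetal centre C2 (cis to H5).

Step 6
Reactants: 11 acetal lactone
Product: 13 hydroxy lactone, via potassium enolate 12 (not isolated)
Conditions: KN(SiMe3)2 (1.3 equiv), THF, −78 °C to 23 °C; AcOH
Reagents that add atoms: none
Why: Proposed new method: KN(SiMe3)2 removes the C1–H of 11 to give lactone enolate 12, in which the acetal C2–O bond to the oxygen on C1 should homolyse to a tethered radical pair (semidione-type ketyl of the α-keto lactone and α-alkoxy-3,4-dimethoxybenzyl radical) that recombines at C1, i.e. a [1,2]-Wittig rearrangement that expels the former acetal oxygen from the six-membered ring and leaves it as the C1 alkoxide. The closest known reactions are the acetal [1,2]-Wittig rearrangement (O-glycoside to C-glycoside carbinol) and the [1,2]-Wittig shift of α-benzyloxy lactam enolates; an enolate-driven acetal shift with ring contraction has not been shown, but the weaker push of an enolate is offset by the doubly stabilised migrating radical and by the gain from enolate to alkoxide and from C–O to C–C. Ring A (C2–O3–C4–C5–C1) is closed by intramolecular radical–radical recombination forming C1–C2, a five-membered closure that is formally a 1,2-shift and contracts the 1,3-dioxane by one atom. The quaternary centre C1 is controlled by the O3–C4 tether on C5, which lets C2 reach only the lactone face bearing C4, so rings A and B must come out cis-fused with the hydroxyl cis to H5. C2 is controlled by the acetal centre of 11: migration with retention, the norm in acetal [1,2]-Wittig shifts, turns the equatorial aryl group (cis to H5) into the exo aryl group cis to the C1 hydroxyl, which is also the less hindered mode of recombination. The step needs recombination at carbon C1 in preference to fragmentation or bonding at the enolate oxygen, which the five-membered tether and the lack of any leaving group on C5 secure.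

Step 7
Reactants: 13 hydroxy lactone
Product: 15 (+)-gmelinol, via lactol 14 (not isolated)
Conditions: i-Bu2AlH (3 equiv), CH2Cl2, −78 °C; aq. KNaC4H4O6; then Et3SiH, BF3·OEt2, CH2Cl2, −78 to −40 °C
Reagents that add atoms: none
Why: In this two-stage lactone-to-ether reduction i-Bu2AlH should stop at the lactol at −78 °C, and BF3-promoted ionisation to the C8 oxocarbenium ion with hydride transfer from Et3SiH (ionic hydrogenation) should give the C8 methylene at a temperature where the benzylic ethers at C2 and C6 do not ionise, with no stereocentre formed or touched.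

Compound list
1 | (R)-4-benzyl-1,3-oxazolidin-2-one | O=C1N[C@H](Cc2ccccc2)CO1 | starting material
2 | methyl 4-chloro-4-oxobutanoate | COC(=O)CCC(Cl)=O | starting material
3 | succinate imide: methyl 4-[(4R)-4-benzyl-2-oxo-1,3-oxazolidin-3-yl]-4-oxobutanoate | COC(=O)CCC(=O)N1[C@H](Cc2ccccc2)COC1=O | intermediate
4 | 3,4-dimethoxybenzaldehyde (veratraldehyde) | COc1ccc(C=O)cc1OC | starting material
5 | TMS aldol ether: methyl (3S,4R)-3-{[(4R)-4-benzyl-2-oxo-1,3-oxazolidin-3-yl]carbonyl}-4-(3,4-dimethoxyphenyl)-4-(trimethylsilyloxy)butanoate | O=C(N1[C@H](Cc2ccccc2)COC1=O)[C@@H](CC(=O)OC)[C@@H](O[Si](C)(C)C)c1ccc(OC)c(OC)c1 | intermediate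
6 | aldol hydroxy ester (anti): methyl (3S,4R)-3-{[(4R)-4-benzyl-2-oxo-1,3-oxazolidin-3-yl]carbonyl}-4-(3,4-dimethoxyphenyl)-4-hydroxybutanoate | O=C(N1[C@H](Cc2ccccc2)COC1=O)[C@@H](CC(=O)OC)[C@@H](O)c1ccc(OC)c(OC)c1 | intermediate
7 | cis-lactone imide: (4R)-4-benzyl-3-{[(2R,3S)-2-(3,4-dimethoxyphenyl)-5-oxooxolan-3-yl]carbonyl}-1,3-oxazolidin-2-one | O=C(N1[C@H](Cc2ccccc2)COC1=O)[C@@H]1[C@@H](OC(=O)C1)c1ccc(OC)c(OC)c1 | intermediate
8 | hydroxymethyl lactone: (4R,5R)-5-(3,4-dimethoxyphenyl)-4-(hydroxymethyl)oxolan-2-one (aryl and CH2OH cis) | OC[C@@H]1[C@@H](OC(=O)C1)c1ccc(OC)c(OC)c1 | intermediate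
9 | disodium alkoxide enolate of 8 | [Na+].[Na+].[O-]C[C@@H]1[C@@H](OC([O-])=C1)c1ccc(OC)c(OC)c1 | intermediate
10 | diol lactone: (3S,4S,5R)-5-(3,4-dimethoxyphenyl)-3-hydroxy-4-(hydroxymethyl)oxolan-2-one (3-OH trans to 4-CH2OH; 4-CH2OH cis to 5-aryl) | OC[C@@H]1[C@@H](OC(=O)[C@H]1O)c1ccc(OC)c(OC)c1 | intermediate
11 | acetal lactone: (1S,3S,6R,7R)-3,7-bis(3,4-dimethoxyphenyl)-2,4,8-trioxabicyclo[4.3.0]nonan-9-one (trans-fused; 3-aryl equatorial) | COc1ccc(cc1OC)[C@H]2OC[C@@H]3[C@@H](OC(=O)[C@H]3O2)c4ccc(OC)c(OC)c4 | intermediate
12 | potassium enolate of 11 | [K+].COc1ccc(cc1OC)[C@H]2OC[C@@H]3[C@@H](OC([O-])=C3O2)c4ccc(OC)c(OC)c4 | intermediate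
13 | hydroxy lactone: (1R,2R,5R,6R)-2,6-bis(3,4-dimethoxyphenyl)-1-hydroxy-3,7-dioxabicyclo[3.3.0]octan-8-one | COc1ccc([C@H]2OC[C@@H]3[C@H](c4ccc(OC)c(OC)c4)OC(=O)[C@]23O)cc1OC | intermediate
14 | lactol: (1R,2R,5R,6R)-2,6-bis(3,4-dimethoxyphenyl)-3,7-dioxabicyclo[3.3.0]octane-1,8-diol (both C8 epimers) | COc1ccc([C@H]2OC[C@@H]3[C@H](c4ccc(OC)c(OC)c4)OC(O)[C@]23O)cc1OC | intermediate
15 | (+)-gmelinol: (1S,2R,5R,6R)-2,6-bis(3,4-dimethoxyphenyl)-3,7-dioxabicyclo[3.3.0]octan-1-ol | COc1ccc([C@H]2OC[C@@H]3[C@H](c4ccc(OC)c(OC)c4)OC[C@]23O)cc1OC | target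

Total step count: 7. Longest linear sequence: 7 steps (from 1 and 2 to 15).

Steps most likely to fail

Step 6. The enolate may resist C–O homolysis, since an ester enolate pushes far less than the carbanions of classical [1,2]-Wittig shifts. The radical pair may also lose the C2 configuration or fragment instead of recombining at C1. The fallback uses known chemistry, sets out from 8 and comes back at 13. Aldehyde 4 is converted into its dimethyl acetal F1 (HC(OMe)3, cat. TsOH, MeOH). Acetal exchange between 8 and F1 (PPTS, CH2Cl2, removal of MeOH) should give the mixed methyl acetal F2 at O3. LiN(i-Pr)2 and Me3SiCl (THF, −78 °C) should give the silyl ketene acetal F3. Catalytic Me3SiOTf (CH2Cl2, −78 °C) ionises the mixed acetal to the O3=C2 oxocarbenium ion, which C1 of the ketene acetal captures in an intramolecular Mukaiyama-type addition. The same C4 tether enforces cis fusion and the aryl group is expected exo, giving the bicyclic lactone F4, which lacks the C1 hydroxyl. KN(SiMe3)2 followed by Davis oxaziridine should hydroxylate C1 on the convex face, the only one compatible with cis fusion, to give 13.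

Step 7. BF3 may ionise the electron-rich benzylic C6–O7 bond, which would epimerise the endo aryl group, or the lactol may open to the α-hydroxy aldehyde and undergo an α-ketol shift. The fallback sets out from 13 and comes back at 15 without any Lewis acid. LiAlH4 (THF, 0 °C) should open the lactone to the triol F5. MsCl (1 equiv) and Et3N (CH2Cl2, −20 °C to rt) should sulfonylate the primary C8 hydroxyl to the primary mesylate F6. The C6 hydroxyl then displaces the mesylate (5-exo-tet etherification) and closes ring B without the benzylic C6–O bond ever being broken.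

Step 4. The free primary alkoxide may translactonise before or after oxygen transfer, and the enolate may add to the sulfonimine by-product. The fallback sets out from 8 and comes back at 11, bypassing 10 and step 5. Alcohol 8 is etherified with 3,4-dimethoxybenzyl trichloroacetimidate (cat. CSA, CH2Cl2) to the 3,4-dimethoxybenzyl ether F7, which carries no free alkoxide. NaN(SiMe3)2 and Davis oxaziridine (THF, −78 °C) should give the hydroxy ether F8 with the hydroxyl trans to the C4 side chain. DDQ (4 Å MS, CH2Cl2, 0 °C) oxidises the benzyl ether to its oxocarbenium ion, which the C1 hydroxyl traps (oxidative acetalisation) to give 11.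

Further compounds
F1 | step 6 | 3,4-dimethoxybenzaldehyde dimethyl acetal | COc1ccc(C(OC)OC)cc1OC
F2 | step 6 | mixed methyl acetal of 8 at O3 (both epimers at the acetal carbon) | COc1ccc(C(OC)OC[C@@H]2[C@@H](OC(=O)C2)c2ccc(OC)c(OC)c2)cc1OC
F3 | step 6 | trimethylsilyl ketene acetal of F2 | COc1ccc(C(OC)OC[C@@H]2[C@@H](OC(O[Si](C)(C)C)=C2)c2ccc(OC)c(OC)c2)cc1OC
F4 | step 6 | bicyclic lactone without the C1 hydroxyl: 2,6-bis(3,4-dimethoxyphenyl)-3,7-dioxabicyclo[3.3.0]octan-8-one (2-aryl exo, 6-aryl endo) | COc1ccc([C@H]2OC[C@@H]3[C@H](c4ccc(OC)c(OC)c4)OC(=O)[C@H]23)cc1OC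
F5 | step 7 | triol from lactone opening of 13 | COc1ccc([C@H]2OC[C@H]([C@@H](O)c3ccc(OC)c(OC)c3)[C@]2(O)CO)cc1OC
F6 | step 7 | primary mesylate of F5 | COc1ccc([C@H]2OC[C@H]([C@@H](O)c3ccc(OC)c(OC)c3)[C@]2(O)COS(C)(=O)=O)cc1OC
F7 | step 4 | 3,4-dimethoxybenzyl ether of 8 | COc1ccc(COC[C@@H]2[C@@H](OC(=O)C2)c2ccc(OC)c(OC)c2)cc1OC
F8 | step 4 | α-hydroxy lactone 3,4-dimethoxybenzyl ether (hydroxyl trans to the side chain) | COc1ccc(COC[C@@H]2[C@@H](OC(=O)[C@H]2O)c2ccc(OC)c(OC)c2)cc1OC
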